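(The constants were set for the occasion; what happens was integrated by code.)

We choose to reckon this flask from its reagent charge, treating target as the small remainder of a large pool.

substrate 0.30 M (in portions, 4); reagent 0.180 M; time 50 min; the portions of substrate follow each other after 0.80 s, the first at the start

    substrate + reagent → target (k1 = 0.63 L mol⁻¹ s⁻¹)
    substrate + reagent → isomer of the product A (k2 = 0.23 L mol⁻¹ s⁻¹)
    target ⇌ isomer of the product B (K3 = 3.8, k3 = 0.045 s⁻¹)

* how much target there is at 50 min, in percent of the substrate charged
* how much isomer of the product B there is at 50 min, in percent of the substrate charged
* amount of target if the flask were left three thousand times as long, in percent of the substrate charged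

Two numbers seem not to fit in this flask: target forms 2.74 times as fast as isomer of the product A, yet by our reckoning it ends with less.

Reagent is the limiting reagent, charged at less than substrate. Both substrate steps have the same rate form, so a share f = 0.733 of the reagent consumed gives target. In the tail after the dosing, once reagent has fallen far below the substrate excess of 0.120 M, reagent loss is pseudo-first-order, with a half-life of about 0.112 min, much shorter than the 50 min. Target and isomer of the product B relax together with a half-life of 0.203 min, also much shorter.

The pool of these two therefore holds 44.0 % of the substrate charged, and isomer of the product A holds 16.0 %. Target keeps one part in 4.80 of the pool, giving Y = 9.16 %. We call Y the equilibrated target share: reagent per substrate charged, times f, divided by one plus the equilibrium constant. The contradiction clears: the first step wins the branching, but equilibrium passes most of its product on, leaving target below isomer of the product A. Isomer of the product B gets 34.8 %, and we expect a longer wait to leave Y unchanged.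

The forecast gives the same: 9.16 % of target, 34.8 % of isomer of the product B and 9.16 % after the long wait, on the ground that “Both substrate channels have the same rate form”.

The simulation gives 9.16 %, 34.8 % and 9.16 %.

Integrating the portions thus returns Y. This flask stops with 40 % of its substrate left and 0 % of its reagent, because of the falling level of reagent: conversion of substrate is 60.0 % in the run as it is and 100 % in the run without that fall.

For the neighbouring flask with 1.2 M of substrate, Y gives 2.29 %; its simulation gives 2.29 %.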